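**Retrosynthetic overview**
- The target is reached by desilylation of its 4'-O-triisopropylsilyl ether; ring B and its methoxy group are carried through from a benzoate.
- Rings C and A arise in one pot from an open-chain δ-hydroxy-β-diketone that ends in a 5-lavandulyl-1,3-dioxin-4-one. Ring C closes first through the O1–C8a bond (the C2 hydroxyl condenses onto the C8a ketone). Ring A closes second through C4a–C5 (the dioxinone releases an acylketene that is captured by C4a, then aromatisation).
- Enabling feature: C8a is both the β-carbon of the C4 ketone in ring C and one of the three oxygen-bearing carbons (C5, C7, C8a) of the phloroglucinol-type ring A. Hence C2–C8a is a masked aldol/1,3-diketone and C5–C8 a masked acylketene that already carries the C6 side chain, so lavandulyl can only end at C6 and hydrogen at C8.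
- The precursor comes from a Claisen union (C4–C4a) of a keto-dioxinone dianion with an (S)-β-hydroxy N-methoxy-N-methylamide; C2 is set by asymmetric transfer hydrogenation.
- The keto-dioxinone comes from acetylation of a 5-lavandulyl dioxinone, made by Negishi coupling of 5-iododioxinone with a lavandulylzinc reagent; the side-chain centre is set by an Evans deconjugative alkylation.

Key step: step 12

Remark: flavanone numbering (O1, C2, C3, C4, C4a, C5 to C8, C8a) is used for all open-chain intermediates; the side-chain centre, (S) when bound to an sp2 carbon as in the target, has the spatial arrangement of (R)-lavandulol; the simple building blocks and reagents are taken to be commercial.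

**Step 1**
Reactants: 1 (4R)-4-benzyl-1,3-oxazolidin-2-one; 2 3-methylbut-2-enoyl chloride
Product: 3 (4R)-4-benzyl-3-(3-methylbut-2-enoyl)-1,3-oxazolidin-2-one
Conditions: n-BuLi, THF, −78 °C; then 2, −78 → 0 °C
Reagents that add atoms: 3-methylbut-2-enoyl chloride (2), CC(C)=CC(=O)Cl
Why: The lithium salt of the oxazolidinone is N-acylated by the acid chloride (imide formation); no stereocentre is created and the auxiliary centre is untouched.

**Step 2**
Reactants: 3 (4R)-4-benzyl-3-(3-methylbut-2-enoyl)-1,3-oxazolidin-2-one; 4 1-bromo-3-methylbut-2-ene (prenyl bromide)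
Product: 5 (4R)-4-benzyl-3-[(2R)-5-methyl-2-(prop-1-en-2-yl)hex-4-enoyl]-1,3-oxazolidin-2-one
Conditions: NaN(SiMe3)2, THF, −78 °C; then 4, −78 → −40 °C
Reagents that add atoms: prenyl bromide (4), CC(C)=CCBr
Why: Evans asymmetric alkylation in its deconjugative mode: γ-deprotonation gives the chelated sodium (Z)-dienolate, which should be alkylated at the α-carbon on the face opposite the benzyl group, so that the (2R) centre of the side chain is set by the auxiliary and the double bond moves into the isopropenyl position.

**Step 3**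
Reactants: 5 (4R)-4-benzyl-3-[(2R)-5-methyl-2-(prop-1-en-2-yl)hex-4-enoyl]-1,3-oxazolidin-2-one
Product: 6 (2R)-5-methyl-2-(prop-1-en-2-yl)hex-4-en-1-ol [(R)-lavandulol]
Conditions: LiBH4, MeOH (1 equiv), Et2O, 0 °C
Reagents that add atoms: none
Why: Reductive cleavage of the N-acyl oxazolidinone by LiBH4 should give the primary alcohol and return the auxiliary, and the α-centre is not enolised under these hydride conditions.

**Step 4**
Reactants: 6 (R)-lavandulol; 7 iodine
Product: 8 (3R)-3-(iodomethyl)-2,6-dimethylhepta-1,5-diene [(R)-lavandulyl iodide]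
Conditions: I2, PPh3, imidazole, CH2Cl2, 0 → 23 °C
Reagents that add atoms: iodine (7), II
Why: Appel-type iodination substitutes the primary hydroxyl by SN2 at CH2, one carbon away from the stereocentre, which is therefore retained.

**Step 5**
Reactants: 9 2,2,6-trimethyl-4H-1,3-dioxin-4-one; 10 N-iodosuccinimide
Product: 11 5-iodo-2,2,6-trimethyl-4H-1,3-dioxin-4-one
Conditions: NIS, AcOH, 23 °C, dark
Reagents that add atoms: N-iodosuccinimide (10), O=C1CCC(=O)N1I
Why: Electrophilic iodination at C5 of the dioxinone, the nucleophilic α-carbon of a vinylogous ester, is a standard preparation of α-iodoenones.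

**Step 6**
Reactants: 8 (R)-lavandulyl iodide; 11 5-iodo-2,2,6-trimethyl-4H-1,3-dioxin-4-one
Product: 13 2,2,6-trimethyl-5-[(2S)-5-methyl-2-(prop-1-en-2-yl)hex-4-en-1-yl]-4H-1,3-dioxin-4-one, via lavandulylzinc iodide 12 (not isolated)
Conditions: 8, Zn dust (activated with BrCH2CH2Br and Me3SiCl), LiCl, THF, 35 °C; then 11, Pd(OAc)2 (3 mol %), SPhos (6 mol %), THF, 23 °C
Reagents that add atoms: none
Why: Zinc insertion into the primary iodide followed by Negishi sp3–sp2 cross-coupling with the α-iodoenone, with a ligand that favours reductive elimination over β-hydride elimination; the stereocentre is β to the metal and is not touched.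

**Step 7**
Reactants: 13 5-lavandulyl-2,2,6-trimethyl-4H-1,3-dioxin-4-one; 14 N-methoxy-N-methylacetamide
Product: 15 2,2-dimethyl-5-[(2S)-5-methyl-2-(prop-1-en-2-yl)hex-4-en-1-yl]-6-(2-oxopropyl)-4H-1,3-dioxin-4-one
Conditions: LiN(iPr)2, THF, −78 °C; then 14, −78 → −40 °C; AcOH
Reagents that add atoms: N-methoxy-N-methylacetamide (14), CC(=O)N(C)OC
Why: γ-Deprotonation gives the lithium dienolate of the dioxinone, which is acylated at the 6-methyl carbon by the N-methoxy-N-methylamide (crossed Claisen condensation), the stable tetrahedral adduct preventing proton transfer and double acylation.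

**Step 8**
Reactants: 16 methyl 4-hydroxy-2-methoxybenzoate; 17 chlorotriisopropylsilane
Product: 18 methyl 2-methoxy-4-[(triisopropylsilyl)oxy]benzoate
Conditions: iPr3SiCl, imidazole, DMF, 23 °C
Reagents that add atoms: chlorotriisopropylsilane (17), CC(C)[Si](Cl)(C(C)C)C(C)C
Why: Silylation of the phenol (silyl ether protection) installs a group that survives lithium amides and mild acid and is removed at the end by fluoride.

**Step 9**
Reactants: 18 methyl 2-methoxy-4-[(triisopropylsilyl)oxy]benzoate; 14 N-methoxy-N-methylacetamide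
Product: 19 N-methoxy-3-{2-methoxy-4-[(triisopropylsilyl)oxy]phenyl}-N-methyl-3-oxopropanamide
Conditions: 14 (2.2 equiv), LiN(iPr)2 (2.3 equiv), THF, −78 °C; then 18, −78 → −20 °C; AcOH
Reagents that add atoms: N-methoxy-N-methylacetamide (14), CC(=O)N(C)OC
Why: Crossed Claisen condensation of the lithium enolate of the acetamide with the methyl ester, driven by deprotonation of the β-keto amide by the second equivalent of enolate.

**Step 10**
Reactants: 19 N-methoxy-3-{2-methoxy-4-[(triisopropylsilyl)oxy]phenyl}-N-methyl-3-oxopropanamide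
Product: 20 (3S)-3-hydroxy-N-methoxy-3-{2-methoxy-4-[(triisopropylsilyl)oxy]phenyl}-N-methylpropanamide
Conditions: RuCl[(S,S)-TsDPEN](p-cymene) (1 mol %), HCO2H/Et3N (5:2), EtOAc, 25 °C
Reagents that add atoms: none
Why: Noyori–Ikariya asymmetric transfer hydrogenation of the aryl ketone, in which the (S,S)-ligand, through the CH/π contact between p-cymene and the aryl group, is expected by analogy with aryl alkyl ketones to deliver hydride to the face that gives the (S) carbinol, the future C2.

**Step 11**
Reactants: 15 5-lavandulyl-6-(2-oxopropyl)-2,2-dimethyl-4H-1,3-dioxin-4-one; 20 (3S)-β-hydroxy N-methoxy-N-methylamide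
Product: 21 6-[(6S)-6-hydroxy-6-{2-methoxy-4-[(triisopropylsilyl)oxy]phenyl}-2,4-dioxohexyl]-2,2-dimethyl-5-[(2S)-5-methyl-2-(prop-1-en-2-yl)hex-4-en-1-yl]-4H-1,3-dioxin-4-one
Conditions: 15, LiN(iPr)2 (2.1 equiv), THF, −78 °C; then 20 pre-treated with LiN(SiMe3)2 (1.0 equiv), THF, −78 → −20 °C; AcOH, −78 °C
Reagents that add atoms: none
Why: Claisen condensation of the terminal carbon of the 1,3-dicarbonyl dianion with the N-methoxy-N-methylamide forms the C4–C4a bond, the carbinol being masked as its lithium alkoxide so that the C2 centre is carried through unchanged.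

**Step 12**
Reactants: 21 open-chain δ-hydroxy-β-diketo dioxinone
Product: 24 (2S)-5,7-dihydroxy-2-{2-methoxy-4-[(triisopropylsilyl)oxy]phenyl}-6-[(2S)-5-methyl-2-(prop-1-en-2-yl)hex-4-en-1-yl]-2,3-dihydro-4H-chromen-4-one, via dihydropyranone 22 (not isolated), via acylketene 23 (not isolated)
Conditions: PPTS (10 mol %), 4 Å MS, PhMe (2 mM), 40 °C; then 110 °C, N2 sweep
Reagents that add atoms: none
Why: Proposed new method: PPTS first lets the C2 hydroxyl add to the C8a ketone of the 1,3-diketone (6-exo-trig hemiketalisation, then loss of water to the vinylogous ester 22), which closes ring C through the O1–C8a bond without touching C2, so that (2S) is carried over from 20 and no new stereocentre is formed. Heating then expels acetone from the dioxinone by retro-[4+2] to give acylketene 23, whose enol is a dienylketene (C5=C6, C7=C8, C8a=C4a) that closes ring A by a thermally allowed 6π-electrocyclisation (equivalently a C-acylation of the nucleophilic C4a by the ketene carbon C5) and tautomerises to the phenol. The closest known reactions are the acid-catalysed cyclodehydration of δ-hydroxy-β-diketones to 2,3-dihydro-4H-pyran-4-ones, the thermal release and intramolecular capture of acylketenes from dioxinones, and the dienylketene electrocyclisation that ends the Danheiser benzannulation; their union on a vinylogous ester to give an acylphloroglucinol ring is untested. The selectivity needed is C-acylation at C4a over pyranone formation and over intermolecular ketene capture, and the order of events should secure it: once O1 is the ring C ether no oxygen can reach C5 through a six-membered ring, the free hydroxyl is gone, the inward substituent on C4a is hydrogen, and high dilution disfavours dimerisation. The substitution of ring A (hydroxyls at C5 and C7, lavandulyl at C6, hydrogen at C8) follows from the connectivity of the chain and needs no control.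

**Step 13**
Reactants: 24 4'-O-triisopropylsilyl flavanone
Product: 25 (2S)-5,7-dihydroxy-2-(4-hydroxy-2-methoxyphenyl)-6-[(2S)-5-methyl-2-(prop-1-en-2-yl)hex-4-en-1-yl]-2,3-dihydro-4H-chromen-4-one (CNP0102823.1)
Conditions: Bu4NF, AcOH (1:1), THF, 0 °C
Reagents that add atoms: none
Why: Fluoride cleavage of the aryl silyl ether, buffered by AcOH so that the flavanone is not exposed to free base and C2 should not epimerise through retro-oxa-Michael ring opening.

**Compound list**
1 | (4R)-4-benzyl-1,3-oxazolidin-2-one | O=C1OC[C@@H](Cc2ccccc2)N1 | starting material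
2 | 3-methylbut-2-enoyl chloride | CC(C)=CC(=O)Cl | starting material
3 | (4R)-4-benzyl-3-(3-methylbut-2-enoyl)-1,3-oxazolidin-2-one | CC(C)=CC(=O)N1[C@H](Cc2ccccc2)COC1=O | intermediate
4 | 1-bromo-3-methylbut-2-ene (prenyl bromide) | CC(C)=CCBr | starting material
5 | (4R)-4-benzyl-3-[(2R)-5-methyl-2-(prop-1-en-2-yl)hex-4-enoyl]-1,3-oxazolidin-2-one | C=C(C)[C@@H](CC=C(C)C)C(=O)N1[C@H](Cc2ccccc2)COC1=O | intermediate
6 | (2R)-5-methyl-2-(prop-1-en-2-yl)hex-4-en-1-ol, (R)-lavandulol | C=C(C)[C@@H](CC=C(C)C)CO | intermediate
7 | iodine | II | starting material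
8 | (3R)-3-(iodomethyl)-2,6-dimethylhepta-1,5-diene, (R)-lavandulyl iodide | C=C(C)[C@@H](CC=C(C)C)CI | intermediate
9 | 2,2,6-trimethyl-4H-1,3-dioxin-4-one | CC1=CC(=O)OC(C)(C)O1 | starting material
10 | N-iodosuccinimide | O=C1CCC(=O)N1I | starting material
11 | 5-iodo-2,2,6-trimethyl-4H-1,3-dioxin-4-one | CC1=C(I)C(=O)OC(C)(C)O1 | intermediate
12 | [(2R)-5-methyl-2-(prop-1-en-2-yl)hex-4-en-1-yl]zinc iodide (formed in the flask) | C=C(C)[C@@H](CC=C(C)C)C[Zn]I | intermediate
13 | 2,2,6-trimethyl-5-[(2S)-5-methyl-2-(prop-1-en-2-yl)hex-4-en-1-yl]-4H-1,3-dioxin-4-one | C=C(C)[C@@H](CC=C(C)C)CC1=C(C)OC(C)(C)OC1=O | intermediate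
14 | N-methoxy-N-methylacetamide | CC(=O)N(C)OC | starting material
15 | 2,2-dimethyl-5-[(2S)-5-methyl-2-(prop-1-en-2-yl)hex-4-en-1-yl]-6-(2-oxopropyl)-4H-1,3-dioxin-4-one | C=C(C)[C@@H](CC=C(C)C)CC1=C(CC(C)=O)OC(C)(C)OC1=O | intermediate
16 | methyl 4-hydroxy-2-methoxybenzoate | COC(=O)c1ccc(O)cc1OC | starting material
17 | chlorotriisopropylsilane | CC(C)[Si](Cl)(C(C)C)C(C)C | starting material
18 | methyl 2-methoxy-4-[(triisopropylsilyl)oxy]benzoate | COC(=O)c1ccc(O[Si](C(C)C)(C(C)C)C(C)C)cc1OC | intermediate
19 | N-methoxy-3-{2-methoxy-4-[(triisopropylsilyl)oxy]phenyl}-N-methyl-3-oxopropanamide | CON(C)C(=O)CC(=O)c1ccc(O[Si](C(C)C)(C(C)C)C(C)C)cc1OC | intermediate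
20 | (3S)-3-hydroxy-N-methoxy-3-{2-methoxy-4-[(triisopropylsilyl)oxy]phenyl}-N-methylpropanamide | CON(C)C(=O)C[C@@H](c1ccc(O[Si](C(C)C)(C(C)C)C(C)C)cc1OC)O | intermediate
21 | 6-[(6S)-6-hydroxy-6-{2-methoxy-4-[(triisopropylsilyl)oxy]phenyl}-2,4-dioxohexyl]-2,2-dimethyl-5-[(2S)-5-methyl-2-(prop-1-en-2-yl)hex-4-en-1-yl]-4H-1,3-dioxin-4-one (drawn as the triketo tautomer; enol and cyclic hemiketal forms are expected in equilibrium) | C=C(C)[C@@H](CC=C(C)C)CC1=C(CC(=O)CC(=O)C[C@@H](c2ccc(O[Si](C(C)C)(C(C)C)C(C)C)cc2OC)O)OC(C)(C)OC1=O | intermediate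
22 | 6-{[(2S)-2-{2-methoxy-4-[(triisopropylsilyl)oxy]phenyl}-4-oxo-3,4-dihydro-2H-pyran-6-yl]methyl}-2,2-dimethyl-5-[(2S)-5-methyl-2-(prop-1-en-2-yl)hex-4-en-1-yl]-4H-1,3-dioxin-4-one (formed in the flask) | C=C(C)[C@@H](CC=C(C)C)CC1=C(CC2=CC(=O)C[C@@H](c3ccc(O[Si](C(C)C)(C(C)C)C(C)C)cc3OC)O2)OC(C)(C)OC1=O | intermediate
23 | (2S)-2-{2-methoxy-4-[(triisopropylsilyl)oxy]phenyl}-6-[(5S)-8-methyl-2-oxo-3-(oxomethylidene)-5-(prop-1-en-2-yl)non-7-en-1-yl]-2,3-dihydro-4H-pyran-4-one, the acylketene left when 22 loses acetone (formed in the flask) | C=C(C)[C@@H](CC=C(C)C)CC(=C=O)C(=O)CC1=CC(=O)C[C@@H](c2ccc(O[Si](C(C)C)(C(C)C)C(C)C)cc2OC)O1 | intermediate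
24 | (2S)-5,7-dihydroxy-2-{2-methoxy-4-[(triisopropylsilyl)oxy]phenyl}-6-[(2S)-5-methyl-2-(prop-1-en-2-yl)hex-4-en-1-yl]-2,3-dihydro-4H-chromen-4-one | C=C(C)[C@@H](CC=C(C)C)Cc1c(O)cc2c(c1O)C(=O)C[C@@H](c1ccc(O[Si](C(C)C)(C(C)C)C(C)C)cc1OC)O2 | intermediate
25 | (2S)-5,7-dihydroxy-2-(4-hydroxy-2-methoxyphenyl)-6-[(2S)-5-methyl-2-(prop-1-en-2-yl)hex-4-en-1-yl]-2,3-dihydro-4H-chromen-4-one (CNP0102823.1) | C=C(C)[C@@H](CC=C(C)C)Cc1c(O)cc2c(c1O)C(=O)C[C@@H](c1ccc(O)cc1OC)O2 | target

**Totals**
Total step count: 13. Longest linear sequence: 9 steps (steps 1, 2, 3, 4, 6, 7, 11, 12, 13).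

**Steps most likely to fail**

1. Step 12 (proposed new method). The acylketene may be consumed by dimerisation or by [2+2]/ene reaction with the side-chain alkenes before C4a attacks. Under the acid stage the aldol unit may lose water by β-elimination, or ionise at the electron-rich benzylic C2, before ring C closes.
Fallback, from 21 back to 24, in three operations that each have precedent as a reaction type: 21 is taken through the acid stage alone (PPTS, CH2Cl2, 23 °C) and dihydropyranone 22 is isolated. Heating 22 in toluene with methanol at 110 °C opens the dioxinone through the same acylketene, now captured by methanol, to the methyl β-keto ester F1 (both epimers at the ester-bearing carbon). F1 is then closed by a biomimetic polyketide Claisen cyclisation with Mg(OMe)2 in methanol at 23 °C: the magnesium dienolate formed at C8 attacks the ester through C4a, methanol is lost and the ring aromatises to 24. This stage is basic, so ring C could open reversibly and the configuration at C2 would have to be verified.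

2. Step 11. Acylation of the dianion may be slow when the amide carries a lithium alkoxide, and warming to force it may bring retro-aldol cleavage or proton transfer that quenches the dianion.
Fallback, from 20 back to 21: 20 is silylated (Et3SiCl, imidazole, CH2Cl2) to the triethylsilyl ether F2, which is condensed with the dianion of 15 as in step 11 to give the silyl-protected precursor F3. The triethylsilyl group is then removed in the presence of the aryl triisopropylsilyl ether with HF·pyridine buffered with pyridine (THF, 0 °C), which returns 21.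

3. Step 6. β-Hydride elimination from the alkylpalladium intermediate (it would give a conjugated diene) may outrun reductive elimination, and homoallyl/cyclopropylcarbinyl radical rearrangement during zinc insertion would scramble the side-chain centre.
Fallback, from 8 back to 13, builds the dioxinone around the side chain instead of coupling onto it: the sodium enolate of tert-butyl acetoacetate (NaH, DMF, 50 °C) is C-alkylated with 8 to give the tert-butyl β-keto ester F4 (both epimers at C2). F4 is converted into 13 with acetone, Ac2O and catalytic H2SO4 at 0 °C, the standard dioxinone synthesis from tert-butyl β-keto esters, with the acid exposure kept short because of the two alkenes.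

**Further compounds**
F1 | step 12 | methyl (4S)-2-{[(2S)-2-{2-methoxy-4-[(triisopropylsilyl)oxy]phenyl}-4-oxo-3,4-dihydro-2H-pyran-6-yl]acetyl}-7-methyl-4-(prop-1-en-2-yl)oct-6-enoate (both epimers at C2) | C=C(C)[C@@H](CC=C(C)C)CC(C(=O)OC)C(=O)CC1=CC(=O)C[C@@H](c2ccc(O[Si](C(C)C)(C(C)C)C(C)C)cc2OC)O1
F2 | step 11 | (3S)-N-methoxy-3-{2-methoxy-4-[(triisopropylsilyl)oxy]phenyl}-N-methyl-3-[(triethylsilyl)oxy]propanamide | CON(C)C(=O)C[C@@H](c1ccc(O[Si](C(C)C)(C(C)C)C(C)C)cc1OC)O[Si](CC)(CC)CC
F3 | step 11 | 6-[(6S)-6-{2-methoxy-4-[(triisopropylsilyl)oxy]phenyl}-2,4-dioxo-6-[(triethylsilyl)oxy]hexyl]-2,2-dimethyl-5-[(2S)-5-methyl-2-(prop-1-en-2-yl)hex-4-en-1-yl]-4H-1,3-dioxin-4-one | C=C(C)[C@@H](CC=C(C)C)CC1=C(CC(=O)CC(=O)C[C@@H](c2ccc(O[Si](C(C)C)(C(C)C)C(C)C)cc2OC)O[Si](CC)(CC)CC)OC(C)(C)OC1=O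
F4 | step 6 | tert-butyl (4S)-2-acetyl-7-methyl-4-(prop-1-en-2-yl)oct-6-enoate (both epimers at C2) | C=C(C)[C@@H](CC=C(C)C)CC(C(C)=O)C(=O)OC(C)(C)C
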